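**Retrosynthetic overview**

1. Carotenoid numbering is used (ring C1 = CMe2, C2 and C3 = carbinols, C4 = CH2, C5=C6, chain C7–C15, primes for the sulfated half, O6 = the oxygen on the carbon that becomes C6). The plan rests on the end groups: each is a 1-vinyl-2-methylcyclohexene, ring C1–C6 with C5=C6 conjugated to C7=C8, which is what an exo ring-closing enyne metathesis delivers, and its C6–C1(Me2)–C2(O)–C3 run is the carbon skeleton of (R)-pantolactone with C2 already (R).
2. Target ⇒ global desilylation ⇐ sulfation of O3' ⇐ selective loss of the O3' triethylsilyl group ⇐ Wittig union at C15=C15' of a C20 phosphonium salt (O2 and O3 as TBS ethers) with a C20 aldehyde (O2' TBS, O3' TES).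
3. Each C20 half ⇒ C15 aldehyde + triethyl 3-methyl-4-phosphonocrotonate (C11=C12) ⇒ ring diene + ethyl (E)-3-iodobut-2-enoate (Heck coupling at C8).
4. Both ring dienes ⇒ one protected 6-vinyl ring diene ⇒ acyclic 1,7-enyne by ring-closing enyne metathesis (C5=C6 and C7=C8 formed, ring C1–C6 closed). This is the only ring-forming step; one batch supplies first the unprimed and then the primed ring, before any polyene is built.
5. Enyne ⇒ (R)-pantolactone: reduction, O2/O6 p-methoxybenzylidene acetal, C3 aldehyde, chelation-controlled methallylation (sets C3), reductive acetal opening, oxidation at C6, Seyferth–Gilbert homologation.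

Key step: step 10

Assumption: the hydrogen sulfate drawn for the target is taken as the acid form of the sulfate monoester; it is set free only in the last cold acidification and would in practice be stored as a salt. All polyenes are handled under argon in the dark.

**Route**

Step 1
Reactants: 1 methallyl chloride
Product: 3 tributyl(2-methylallyl)stannane, via (2-methylallyl)magnesium chloride 2 (not isolated)
Conditions: Mg, THF, 0 °C → rt; then Bu3SnCl, 0 °C → rt
Reagents that add atoms: tributyltin chloride, CCCC[Sn](Cl)(CCCC)CCCC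
Why: Grignard formation followed by substitution at tin (transmetalation) is the standard preparation of allylic stannanes, and slow addition in the cold limits Wurtz coupling.

Step 2
Reactants: 4 (R)-pantolactone
Product: 5 (2R)-3,3-dimethylbutane-1,2,4-triol
Conditions: LiAlH4, THF, 0 °C → reflux; aq. NaOH work-up
Reagents that add atoms: none
Why: Hydride reduction of the lactone (ester reduction) gives the triol, and the C2 carbinol, held as its alkoxide, keeps the (R) configuration.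

Step 3
Reactants: 5 (2R)-3,3-dimethylbutane-1,2,4-triol
Product: 6 [(2R,4R)-2-(4-methoxyphenyl)-5,5-dimethyl-1,3-dioxan-4-yl]methanol
Conditions: 4-MeOC6H4CH(OMe)2, CSA (cat.), CH2Cl2, rt
Reagents that add atoms: 4-methoxybenzaldehyde dimethyl acetal, COc1ccc(C(OC)OC)cc1
Why: Acid-catalysed transacetalisation under thermodynamic control gives the six-membered 1,3-dioxane across O2 and O6 with the aryl group and the CH2OH arm both equatorial (cis), in preference to the five-membered acetal, and leaves the primary C3 hydroxyl free.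

Step 4
Reactants: 6 [(2R,4R)-2-(4-methoxyphenyl)-5,5-dimethyl-1,3-dioxan-4-yl]methanol
Product: 7 (2R,4R)-2-(4-methoxyphenyl)-5,5-dimethyl-1,3-dioxane-4-carbaldehyde
Conditions: (COCl)2, DMSO, CH2Cl2, −78 °C; Et3N, −78 → 0 °C
Reagents that add atoms: none
Why: Swern oxidation gives the α-alkoxy aldehyde at low temperature without acid, so the acetal and the C2 stereocentre are kept, and the aldehyde is used at once.

Step 5
Reactants: 7 (2R,4R)-2-(4-methoxyphenyl)-5,5-dimethyl-1,3-dioxane-4-carbaldehyde; 3 tributyl(2-methylallyl)stannane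
Product: 8 (1R)-1-[(2R,4R)-2-(4-methoxyphenyl)-5,5-dimethyl-1,3-dioxan-4-yl]-3-methylbut-3-en-1-ol
Conditions: MgBr2·OEt2, CH2Cl2, −78 → −20 °C
Reagents that add atoms: none
Why: Lewis-acid-mediated carbonyl allylation with an allylstannane under Cram-chelate control, in which magnesium bridges the aldehyde oxygen and the ring oxygen O2 and the stannane attacks the face away from the quaternary C1 (the face the steric Felkin model also predicts), sets C3 as (R), 2,3-syn, the relationship that becomes the trans-diol of the ring.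

Step 6
Reactants: 8 (1R)-1-[(2R,4R)-2-(4-methoxyphenyl)-5,5-dimethyl-1,3-dioxan-4-yl]-3-methylbut-3-en-1-ol
Product: 9 tert-butyl{[(1R)-1-[(2R,4R)-2-(4-methoxyphenyl)-5,5-dimethyl-1,3-dioxan-4-yl]-3-methylbut-3-en-1-yl]oxy}dimethylsilane
Conditions: TBSCl, imidazole, DMAP (cat.), DMF, 40 °C
Reagents that add atoms: tert-butyldimethylsilyl chloride, CC(C)(C)[Si](C)(C)Cl
Why: Imidazole-promoted silylation protects O3 without any Lewis acid, so the p-methoxybenzylidene acetal is untouched.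

Step 7
Reactants: 9 tert-butyl{[(1R)-1-[(2R,4R)-2-(4-methoxyphenyl)-5,5-dimethyl-1,3-dioxan-4-yl]-3-methylbut-3-en-1-yl]oxy}dimethylsilane
Product: 10 (3R,4R)-4-[(tert-butyldimethylsilyl)oxy]-3-[(4-methoxybenzyl)oxy]-2,2,6-trimethylhept-6-en-1-ol
Conditions: i-Bu2AlH, CH2Cl2, −78 → 0 °C; aq. potassium sodium tartrate work-up
Reagents that add atoms: none
Why: Reductive opening of a p-methoxybenzylidene acetal, in which the aluminium hydride binds the less hindered primary oxygen O6, that C–O bond breaks and hydride is delivered to the oxocarbenium ion, leaves the PMB ether on the secondary O2 and frees the neopentyl alcohol.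

Step 8
Reactants: 10 (3R,4R)-4-[(tert-butyldimethylsilyl)oxy]-3-[(4-methoxybenzyl)oxy]-2,2,6-trimethylhept-6-en-1-ol
Product: 11 (3R,4R)-4-[(tert-butyldimethylsilyl)oxy]-3-[(4-methoxybenzyl)oxy]-2,2,6-trimethylhept-6-enal
Conditions: (COCl)2, DMSO, CH2Cl2, −78 °C; Et3N, −78 °C → rt
Reagents that add atoms: none
Why: Swern oxidation of the neopentyl alcohol gives an aldehyde whose α-carbon is quaternary, so it can neither epimerise nor eliminate the β-alkoxy group.

Step 9
Reactants: 11 (3R,4R)-4-[(tert-butyldimethylsilyl)oxy]-3-[(4-methoxybenzyl)oxy]-2,2,6-trimethylhept-6-enal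
Product: 12 tert-butyl{[(4R,5R)-5-[(4-methoxybenzyl)oxy]-2,6,6-trimethyloct-1-en-7-yn-4-yl]oxy}dimethylsilane
Conditions: MeC(O)C(N2)P(O)(OMe)2, K2CO3, MeOH, 0 °C → rt
Reagents that add atoms: dimethyl (1-diazo-2-oxopropyl)phosphonate, COP(=O)(OC)C(=[N+]=[N-])C(C)=O
Why: Seyferth–Gilbert homologation in its Ohira–Bestmann form converts the non-enolisable aldehyde into the terminal alkyne C6≡C7 under mild base that the silyl and PMB ethers tolerate.

Step 10
Reactants: 12 tert-butyl{[(4R,5R)-5-[(4-methoxybenzyl)oxy]-2,6,6-trimethyloct-1-en-7-yn-4-yl]oxy}dimethylsilane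
Product: 13 tert-butyl{[(1R,6R)-6-[(4-methoxybenzyl)oxy]-3,5,5-trimethyl-4-vinylcyclohex-3-en-1-yl]oxy}dimethylsilane
Conditions: second-generation Grubbs catalyst (H2IMes)(PCy3)Cl2Ru=CHPh (10 mol %), ethylene (1 atm), toluene, 80 °C
Reagents that add atoms: none
Why: Under ethylene the catalyst is held as Ru=CH2, which adds to the terminal alkyne with the new C–C bond at C7 and ruthenium on C6; the ruthenacyclobutene opens to a C6 vinylcarbene, this undergoes [2+2] cycloaddition with the C5 isopropenyl group, and cycloreversion forms C5=C6 and releases Ru=CH2, so that the CH2 lost from the alkene returns as C8. The closest known reaction type is the ruthenium-catalysed ring-closing metathesis of 1,7-enynes to 1-vinylcyclohexenes under ethylene, including cases with 1,1-disubstituted alkenes that give a 2-alkyl substituent. Ring C1–C6 closes in the exo mode (C6 becomes a ring atom, C7 stays outside), and no stereocentre is formed, so C2 and C3 pass through unchanged. The step needs exo six-ring closure to win over endo seven-ring closure, alkyne oligomerisation and intermolecular metathesis: the gem-dimethyl group at C1 folds the chain (Thorpe–Ingold effect), the hindered 1,1-disubstituted alkene leaves the alkyne as the only site of initiation, the closing chair can place O2 and O3 both equatorial, and ethylene both suppresses oligomers and offers a second path through the 2-substituted butadiene and diene ring closure to the same product. The vinyl group of 13, flanked by C1 and the C5 methyl group, is too hindered for secondary metathesis.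

Step 11
Reactants: 13 tert-butyl{[(1R,6R)-6-[(4-methoxybenzyl)oxy]-3,5,5-trimethyl-4-vinylcyclohex-3-en-1-yl]oxy}dimethylsilane
Product: 14 (1R,6R)-6-[(tert-butyldimethylsilyl)oxy]-2,2,4-trimethyl-3-vinylcyclohex-3-en-1-ol
Conditions: DDQ, CH2Cl2/aq. Na2HPO4–NaH2PO4 (pH 7), 0 °C
Reagents that add atoms: none
Why: Oxidative PMB ether cleavage (hydride abstraction by DDQ and hydrolysis of the oxocarbenium ion) frees O2, while the diene, twisted by its flanking methyl groups, cannot reach the s-cis geometry needed for cycloaddition with the quinone and the silyl ether is inert.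

Step 12
Reactants: 14 (1R,6R)-6-[(tert-butyldimethylsilyl)oxy]-2,2,4-trimethyl-3-vinylcyclohex-3-en-1-ol
Product: 15 (4R,5R)-4,5-bis[(tert-butyldimethylsilyl)oxy]-1,3,3-trimethyl-2-vinylcyclohex-1-ene
Conditions: TBSOTf, 2,6-lutidine, CH2Cl2, 0 °C → rt
Reagents that add atoms: tert-butyldimethylsilyl trifluoromethanesulfonate, CC(C)(C)[Si](C)(C)OS(=O)(=O)C(F)(F)F
Why: Silylation with the silyl triflate is used because O2 is a neopentyl-type secondary alcohol, and the lutidine buffer protects the diene from acid.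

Step 13
Reactants: 14 (1R,6R)-6-[(tert-butyldimethylsilyl)oxy]-2,2,4-trimethyl-3-vinylcyclohex-3-en-1-ol
Product: 16 (1R,2R)-3,3,5-trimethyl-4-vinylcyclohex-4-ene-1,2-diol
Conditions: Bu4NF, THF, 0 °C → rt
Reagents that add atoms: none
Why: Fluoride-mediated desilylation frees O3 and gives the trans-diol for redifferentiation on the half that will carry the sulfate.

Step 14
Reactants: 16 (1R,2R)-3,3,5-trimethyl-4-vinylcyclohex-4-ene-1,2-diol
Product: 17 (1R,6R)-2,2,4-trimethyl-6-[(triethylsilyl)oxy]-3-vinylcyclohex-3-en-1-ol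
Conditions: Et3SiCl (1.05 equiv), imidazole, CH2Cl2, −40 → 0 °C
Reagents that add atoms: chlorotriethylsilane, CC[Si](Cl)(CC)CC
Why: Regioselective silylation occurs at the C3 hydroxyl, which is flanked by a CH2 group and should react far faster than the C2 hydroxyl next to the gem-dimethyl carbon.

Step 15
Reactants: 17 (1R,6R)-2,2,4-trimethyl-6-[(triethylsilyl)oxy]-3-vinylcyclohex-3-en-1-ol
Product: 18 tert-butyldimethyl{[(1R,6R)-2,2,4-trimethyl-6-[(triethylsilyl)oxy]-3-vinylcyclohex-3-en-1-yl]oxy}silane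
Conditions: TBSOTf, 2,6-lutidine, CH2Cl2, −78 → 0 °C
Reagents that add atoms: tert-butyldimethylsilyl trifluoromethanesulfonate, CC(C)(C)[Si](C)(C)OS(=O)(=O)C(F)(F)F
Why: Silyl triflate silylation caps the hindered O2 while the triethylsilyl ether does not exchange under buffered low-temperature conditions, which gives the labile/robust pair needed to free O3' alone later.

Step 16
Reactants: 19 ethyl but-2-ynoate
Product: 20 ethyl (E)-3-(tributylstannyl)but-2-enoate
Conditions: Bu3SnH, LiN(iPr)2, THF, 0 °C; CuBr·SMe2, −78 °C; then 19, MeOH, −78 °C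
Reagents that add atoms: tributyltin hydride (used as its lithium and copper derivatives), CCCC[SnH](CCCC)CCCC
Why: Stannylcupration of an alkynoate is a syn addition with tin at C3, and protonation of the alkenylcopper at −78 °C before it can isomerise leaves tin trans to the ester, the (E) isomer.

Step 17
Reactants: 20 ethyl (E)-3-(tributylstannyl)but-2-enoate
Product: 21 ethyl (E)-3-iodobut-2-enoate
Conditions: iodine, CH2Cl2, 0 °C
Reagents that add atoms: iodine, [I][I]
Why: Iododestannylation (electrophilic ipso substitution) proceeds with retention of alkene geometry and gives the (E)-β-iodo enoate.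

Step 18
Reactants: 15 (4R,5R)-4,5-bis[(tert-butyldimethylsilyl)oxy]-1,3,3-trimethyl-2-vinylcyclohex-1-ene; 21 ethyl (E)-3-iodobut-2-enoate
Product: 22 ethyl (2E,4E)-5-[(4R,5R)-4,5-bis[(tert-butyldimethylsilyl)oxy]-2,6,6-trimethylcyclohex-1-en-1-yl]-3-methylpenta-2,4-dienoate
Conditions: Pd(OAc)2 (10 mol %), Bu4NCl, K2CO3, DMF, 50 °C
Reagents that add atoms: none
Why: Mizoroki–Heck coupling of an alkenyl iodide with the terminal carbon of a 1,3-diene under ligand-free phase-transfer conditions proceeds by oxidative addition to zerovalent palladium with retention, insertion at the unhindered C8 and syn β-hydride elimination from C8, which should give the (7E,9E) triene ester, while the tetrasubstituted C5=C6 bond cannot insert.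

Step 19
Reactants: 22 ethyl (2E,4E)-5-[(4R,5R)-4,5-bis[(tert-butyldimethylsilyl)oxy]-2,6,6-trimethylcyclohex-1-en-1-yl]-3-methylpenta-2,4-dienoate
Product: 23 (2E,4E)-5-[(4R,5R)-4,5-bis[(tert-butyldimethylsilyl)oxy]-2,6,6-trimethylcyclohex-1-en-1-yl]-3-methylpenta-2,4-dien-1-ol
Conditions: i-Bu2AlH, CH2Cl2, −78 °C; aq. potassium sodium tartrate work-up
Reagents that add atoms: none
Why: Hydride reduction of the ester (1,2-reduction) at −78 °C gives the allylic alcohol without touching the triene or the silyl ethers.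

Step 20
Reactants: 23 (2E,4E)-5-[(4R,5R)-4,5-bis[(tert-butyldimethylsilyl)oxy]-2,6,6-trimethylcyclohex-1-en-1-yl]-3-methylpenta-2,4-dien-1-ol
Product: 24 (2E,4E)-5-[(4R,5R)-4,5-bis[(tert-butyldimethylsilyl)oxy]-2,6,6-trimethylcyclohex-1-en-1-yl]-3-methylpenta-2,4-dienal
Conditions: MnO2, CH2Cl2, rt
Reagents that add atoms: none
Why: Allylic oxidation with MnO2 is selective for the dienylic alcohol and gives the C15 aldehyde without double-bond isomerisation.

Step 21
Reactants: 24 (2E,4E)-5-[(4R,5R)-4,5-bis[(tert-butyldimethylsilyl)oxy]-2,6,6-trimethylcyclohex-1-en-1-yl]-3-methylpenta-2,4-dienal; 25 triethyl 3-methyl-4-phosphonocrotonate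
Product: 26 ethyl (2E,4E,6E,8E)-9-[(4R,5R)-4,5-bis[(tert-butyldimethylsilyl)oxy]-2,6,6-trimethylcyclohex-1-en-1-yl]-3,7-dimethylnona-2,4,6,8-tetraenoate
Conditions: 25, n-BuLi, THF/DMPU, −78 °C; then 24, −78 → 0 °C
Reagents that add atoms: none
Why: Horner–Wadsworth–Emmons olefination with the lithiated vinylogous phosphonate forms C11=C12 as the E alkene and brings in C12–C15, the 13E isomer should predominate and any 13-cis ester is removed by chromatography.

Step 22
Reactants: 26 ethyl (2E,4E,6E,8E)-9-[(4R,5R)-4,5-bis[(tert-butyldimethylsilyl)oxy]-2,6,6-trimethylcyclohex-1-en-1-yl]-3,7-dimethylnona-2,4,6,8-tetraenoate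
Product: 27 (2E,4E,6E,8E)-9-[(4R,5R)-4,5-bis[(tert-butyldimethylsilyl)oxy]-2,6,6-trimethylcyclohex-1-en-1-yl]-3,7-dimethylnona-2,4,6,8-tetraen-1-ol
Conditions: i-Bu2AlH, CH2Cl2, −78 °C; aq. potassium sodium tartrate work-up
Reagents that add atoms: none
Why: Hydride reduction of the conjugated ester (1,2-reduction) gives the retinol-type alcohol, which is carried on without storage.

Step 23
Reactants: 27 (2E,4E,6E,8E)-9-[(4R,5R)-4,5-bis[(tert-butyldimethylsilyl)oxy]-2,6,6-trimethylcyclohex-1-en-1-yl]-3,7-dimethylnona-2,4,6,8-tetraen-1-ol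
Product: 28 [(2E,4E,6E,8E)-9-[(4R,5R)-4,5-bis[(tert-butyldimethylsilyl)oxy]-2,6,6-trimethylcyclohex-1-en-1-yl]-3,7-dimethylnona-2,4,6,8-tetraen-1-yl]triphenylphosphonium bromide
Conditions: PPh3·HBr, CH2Cl2, 0 °C → rt
Reagents that add atoms: triphenylphosphine hydrobromide, [Br-].c1ccc(cc1)[PH+](c1ccccc1)c1ccccc1
Why: Phosphonium salt formation by SN1-type substitution, in which protonation ionises the allylic alcohol to the delocalised polyenyl cation that PPh3 captures at C15, is the standard route to retinyl-type Wittig salts, and the aprotic medium spares the silyl ethers.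

Step 24
Reactants: 18 tert-butyldimethyl{[(1R,6R)-2,2,4-trimethyl-6-[(triethylsilyl)oxy]-3-vinylcyclohex-3-en-1-yl]oxy}silane; 21 ethyl (E)-3-iodobut-2-enoate
Product: 29 ethyl (2E,4E)-5-[(4R,5R)-5-[(tert-butyldimethylsilyl)oxy]-2,6,6-trimethyl-4-[(triethylsilyl)oxy]cyclohex-1-en-1-yl]-3-methylpenta-2,4-dienoate
Conditions: Pd(OAc)2 (10 mol %), Bu4NCl, K2CO3, DMF, 50 °C
Reagents that add atoms: none
Why: The same Mizoroki–Heck coupling at C8 as in step 18 applies, and the triethylsilyl ether is stable to carbonate in DMF.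

Step 25
Reactants: 29 ethyl (2E,4E)-5-[(4R,5R)-5-[(tert-butyldimethylsilyl)oxy]-2,6,6-trimethyl-4-[(triethylsilyl)oxy]cyclohex-1-en-1-yl]-3-methylpenta-2,4-dienoate
Product: 30 (2E,4E)-5-[(4R,5R)-5-[(tert-butyldimethylsilyl)oxy]-2,6,6-trimethyl-4-[(triethylsilyl)oxy]cyclohex-1-en-1-yl]-3-methylpenta-2,4-dien-1-ol
Conditions: i-Bu2AlH, CH2Cl2, −78 °C; aq. potassium sodium tartrate work-up
Reagents that add atoms: none
Why: Hydride reduction of the ester (1,2-reduction) gives the allylic alcohol, and the neutral tartrate work-up keeps the triethylsilyl ether.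

Step 26
Reactants: 30 (2E,4E)-5-[(4R,5R)-5-[(tert-butyldimethylsilyl)oxy]-2,6,6-trimethyl-4-[(triethylsilyl)oxy]cyclohex-1-en-1-yl]-3-methylpenta-2,4-dien-1-ol
Product: 31 (2E,4E)-5-[(4R,5R)-5-[(tert-butyldimethylsilyl)oxy]-2,6,6-trimethyl-4-[(triethylsilyl)oxy]cyclohex-1-en-1-yl]-3-methylpenta-2,4-dienal
Conditions: MnO2, CH2Cl2, rt
Reagents that add atoms: none
Why: Allylic oxidation with MnO2 under neutral conditions gives the C15 aldehyde.

Step 27
Reactants: 31 (2E,4E)-5-[(4R,5R)-5-[(tert-butyldimethylsilyl)oxy]-2,6,6-trimethyl-4-[(triethylsilyl)oxy]cyclohex-1-en-1-yl]-3-methylpenta-2,4-dienal; 25 triethyl 3-methyl-4-phosphonocrotonate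
Product: 32 ethyl (2E,4E,6E,8E)-9-[(4R,5R)-5-[(tert-butyldimethylsilyl)oxy]-2,6,6-trimethyl-4-[(triethylsilyl)oxy]cyclohex-1-en-1-yl]-3,7-dimethylnona-2,4,6,8-tetraenoate
Conditions: 25, n-BuLi, THF/DMPU, −78 °C; then 31, −78 → 0 °C
Reagents that add atoms: none
Why: Horner–Wadsworth–Emmons olefination as in step 21 forms C11'=C12' as the E alkene and completes the C20 chain.

Step 28
Reactants: 32 ethyl (2E,4E,6E,8E)-9-[(4R,5R)-5-[(tert-butyldimethylsilyl)oxy]-2,6,6-trimethyl-4-[(triethylsilyl)oxy]cyclohex-1-en-1-yl]-3,7-dimethylnona-2,4,6,8-tetraenoate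
Product: 33 (2E,4E,6E,8E)-9-[(4R,5R)-5-[(tert-butyldimethylsilyl)oxy]-2,6,6-trimethyl-4-[(triethylsilyl)oxy]cyclohex-1-en-1-yl]-3,7-dimethylnona-2,4,6,8-tetraen-1-ol
Conditions: i-Bu2AlH, CH2Cl2, −78 °C; aq. potassium sodium tartrate work-up
Reagents that add atoms: none
Why: Hydride reduction of the conjugated ester (1,2-reduction) gives the C20 allylic alcohol.

Step 29
Reactants: 33 (2E,4E,6E,8E)-9-[(4R,5R)-5-[(tert-butyldimethylsilyl)oxy]-2,6,6-trimethyl-4-[(triethylsilyl)oxy]cyclohex-1-en-1-yl]-3,7-dimethylnona-2,4,6,8-tetraen-1-ol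
Product: 34 (2E,4E,6E,8E)-9-[(4R,5R)-5-[(tert-butyldimethylsilyl)oxy]-2,6,6-trimethyl-4-[(triethylsilyl)oxy]cyclohex-1-en-1-yl]-3,7-dimethylnona-2,4,6,8-tetraenal
Conditions: MnO2, CH2Cl2, rt
Reagents that add atoms: none
Why: Allylic oxidation with MnO2 gives the retinal-type aldehyde without acid, so the triethylsilyl ether survives.

Step 30
Reactants: 28 C20 phosphonium bromide (O2 and O3 as TBS ethers); 34 C20 aldehyde (O2' TBS and O3' TES)
Product: 37 (all-E)-(2R,3R,2'R,3'R)-2,3,2'-tris(tert-butyldimethylsilyloxy)-3'-(triethylsilyloxy)-β,β-carotene, via phosphonium ylide 35 (not isolated), via 15-cis isomer 36 (not isolated)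
Conditions: NaN(SiMe3)2, THF, −78 °C; then 34, −78 → 0 °C; then heptane, reflux
Reagents that add atoms: none
Why: Wittig olefination of the semi-stabilised polyenyl ylide with the polyenal forms C15=C15' as an E/Z mixture, and the central 15-cis bond, the least hindered cis position of a carotenoid, isomerises thermally to the all-E chain.

Step 31
Reactants: 37 (all-E)-(2R,3R,2'R,3'R)-2,3,2'-tris(tert-butyldimethylsilyloxy)-3'-(triethylsilyloxy)-β,β-carotene
Product: 38 (all-E)-(2R,3R,2'R,3'R)-2,3,2'-tris(tert-butyldimethylsilyloxy)-β,β-caroten-3'-ol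
Conditions: PPTS (cat.), MeOH/CH2Cl2, 0 °C
Reagents that add atoms: none
Why: Acid-catalysed methanolysis removes the triethylsilyl ether, which is far more labile than the three tert-butyldimethylsilyl ethers, so O3' alone is freed.

Step 32
Reactants: 38 (all-E)-(2R,3R,2'R,3'R)-2,3,2'-tris(tert-butyldimethylsilyloxy)-β,β-caroten-3'-ol
Product: 39 pyridinium (all-E)-(2R,3R,2'R,3'R)-2,3,2'-tris(tert-butyldimethylsilyloxy)-β,β-caroten-3'-yl sulfate
Conditions: SO3·pyridine, pyridine/THF, rt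
Reagents that add atoms: sulfur trioxide–pyridine complex, [O-]S(=O)(=O)[n+]1ccccc1
Why: O-Sulfation of the single free hydroxyl by the SO3–pyridine complex gives the sulfate monoester under basic conditions that the polyene and the silyl ethers tolerate.

Step 33
Reactants: 39 pyridinium (all-E)-(2R,3R,2'R,3'R)-2,3,2'-tris(tert-butyldimethylsilyloxy)-β,β-caroten-3'-yl sulfate
Product: 40 (all-E)-(2R,3R,2'R,3'R)-2,3,2'-trihydroxy-β,β-caroten-3'-yl hydrogen sulfate (target)
Conditions: Bu4NF, THF, rt → 40 °C; then cold dilute aq. HCl, extraction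
Reagents that add atoms: none
Why: Fluoride-mediated desilylation cleaves the three Si–O bonds while the sulfate monoester anion is inert to fluoride and base, and brief cold acidification converts the salt into the hydrogen sulfate.

**Compound list**

1 | methallyl chloride (3-chloro-2-methylprop-1-ene) | C=C(C)CCl | starting material
2 | (2-methylallyl)magnesium chloride (not isolated) | C=C(C)C[Mg]Cl | intermediate
3 | tributyl(2-methylallyl)stannane | C=C(C)C[Sn](CCCC)(CCCC)CCCC | intermediate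
4 | (R)-pantolactone | CC1(C)COC(=O)[C@@H]1O | starting material
5 | (2R)-3,3-dimethylbutane-1,2,4-triol | OC[C@H](O)C(C)(C)CO | intermediate
6 | [(2R,4R)-2-(4-methoxyphenyl)-5,5-dimethyl-1,3-dioxan-4-yl]methanol (aryl and CH2OH cis) | OC[C@@H]1O[C@H](c2ccc(OC)cc2)OCC1(C)C | intermediate
7 | (2R,4R)-2-(4-methoxyphenyl)-5,5-dimethyl-1,3-dioxane-4-carbaldehyde | O=C[C@@H]1O[C@H](c2ccc(OC)cc2)OCC1(C)C | intermediate
8 | (1R)-1-[(2R,4R)-2-(4-methoxyphenyl)-5,5-dimethyl-1,3-dioxan-4-yl]-3-methylbut-3-en-1-ol | C=C(C)C[C@@H](O)[C@@H]1O[C@H](c2ccc(OC)cc2)OCC1(C)C | intermediate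
9 | tert-butyl{[(1R)-1-[(2R,4R)-2-(4-methoxyphenyl)-5,5-dimethyl-1,3-dioxan-4-yl]-3-methylbut-3-en-1-yl]oxy}dimethylsilane | C=C(C)C[C@@H](O[Si](C)(C)C(C)(C)C)[C@@H]1O[C@H](c2ccc(OC)cc2)OCC1(C)C | intermediate
10 | (3R,4R)-4-[(tert-butyldimethylsilyl)oxy]-3-[(4-methoxybenzyl)oxy]-2,2,6-trimethylhept-6-en-1-ol | OCC(C)(C)[C@@H](OCc1ccc(OC)cc1)[C@H](O[Si](C)(C)C(C)(C)C)CC(C)=C | intermediate
11 | (3R,4R)-4-[(tert-butyldimethylsilyl)oxy]-3-[(4-methoxybenzyl)oxy]-2,2,6-trimethylhept-6-enal | O=CC(C)(C)[C@@H](OCc1ccc(OC)cc1)[C@H](O[Si](C)(C)C(C)(C)C)CC(C)=C | intermediate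
12 | tert-butyl{[(4R,5R)-5-[(4-methoxybenzyl)oxy]-2,6,6-trimethyloct-1-en-7-yn-4-yl]oxy}dimethylsilane (key-step precursor) | C#CC(C)(C)[C@@H](OCc1ccc(OC)cc1)[C@H](O[Si](C)(C)C(C)(C)C)CC(C)=C | intermediate
13 | tert-butyl{[(1R,6R)-6-[(4-methoxybenzyl)oxy]-3,5,5-trimethyl-4-vinylcyclohex-3-en-1-yl]oxy}dimethylsilane (key-step product) | C=CC1=C(C)C[C@@H](O[Si](C)(C)C(C)(C)C)[C@H](OCc2ccc(OC)cc2)C1(C)C | intermediate
14 | (1R,6R)-6-[(tert-butyldimethylsilyl)oxy]-2,2,4-trimethyl-3-vinylcyclohex-3-en-1-ol | C=CC1=C(C)C[C@@H](O[Si](C)(C)C(C)(C)C)[C@H](O)C1(C)C | intermediate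
15 | (4R,5R)-4,5-bis[(tert-butyldimethylsilyl)oxy]-1,3,3-trimethyl-2-vinylcyclohex-1-ene | C=CC1=C(C)C[C@@H](O[Si](C)(C)C(C)(C)C)[C@H](O[Si](C)(C)C(C)(C)C)C1(C)C | intermediate
16 | (1R,2R)-3,3,5-trimethyl-4-vinylcyclohex-4-ene-1,2-diol | C=CC1=C(C)C[C@@H](O)[C@H](O)C1(C)C | intermediate
17 | (1R,6R)-2,2,4-trimethyl-6-[(triethylsilyl)oxy]-3-vinylcyclohex-3-en-1-ol | C=CC1=C(C)C[C@@H](O[Si](CC)(CC)CC)[C@H](O)C1(C)C | intermediate
18 | tert-butyldimethyl{[(1R,6R)-2,2,4-trimethyl-6-[(triethylsilyl)oxy]-3-vinylcyclohex-3-en-1-yl]oxy}silane | C=CC1=C(C)C[C@@H](O[Si](CC)(CC)CC)[C@H](O[Si](C)(C)C(C)(C)C)C1(C)C | intermediate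
19 | ethyl but-2-ynoate | CC#CC(=O)OCC | starting material
20 | ethyl (E)-3-(tributylstannyl)but-2-enoate | CCOC(=O)/C=C(C)/[Sn](CCCC)(CCCC)CCCC | intermediate
21 | ethyl (E)-3-iodobut-2-enoate | CCOC(=O)/C=C(C)/I | intermediate
22 | ethyl (2E,4E)-5-[(4R,5R)-4,5-bis[(tert-butyldimethylsilyl)oxy]-2,6,6-trimethylcyclohex-1-en-1-yl]-3-methylpenta-2,4-dienoate | CCOC(=O)/C=C(C)/C=C/C1=C(C)C[C@@H](O[Si](C)(C)C(C)(C)C)[C@H](O[Si](C)(C)C(C)(C)C)C1(C)C | intermediate
23 | (2E,4E)-5-[(4R,5R)-4,5-bis[(tert-butyldimethylsilyl)oxy]-2,6,6-trimethylcyclohex-1-en-1-yl]-3-methylpenta-2,4-dien-1-ol | OC/C=C(C)/C=C/C1=C(C)C[C@@H](O[Si](C)(C)C(C)(C)C)[C@H](O[Si](C)(C)C(C)(C)C)C1(C)C | intermediate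
24 | (2E,4E)-5-[(4R,5R)-4,5-bis[(tert-butyldimethylsilyl)oxy]-2,6,6-trimethylcyclohex-1-en-1-yl]-3-methylpenta-2,4-dienal | O=C/C=C(C)/C=C/C1=C(C)C[C@@H](O[Si](C)(C)C(C)(C)C)[C@H](O[Si](C)(C)C(C)(C)C)C1(C)C | intermediate
25 | triethyl 3-methyl-4-phosphonocrotonate | CCOC(=O)/C=C(C)/CP(=O)(OCC)OCC | starting material
26 | ethyl (2E,4E,6E,8E)-9-[(4R,5R)-4,5-bis[(tert-butyldimethylsilyl)oxy]-2,6,6-trimethylcyclohex-1-en-1-yl]-3,7-dimethylnona-2,4,6,8-tetraenoate | CCOC(=O)/C=C(C)/C=C/C=C(C)/C=C/C1=C(C)C[C@@H](O[Si](C)(C)C(C)(C)C)[C@H](O[Si](C)(C)C(C)(C)C)C1(C)C | intermediate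
27 | (2E,4E,6E,8E)-9-[(4R,5R)-4,5-bis[(tert-butyldimethylsilyl)oxy]-2,6,6-trimethylcyclohex-1-en-1-yl]-3,7-dimethylnona-2,4,6,8-tetraen-1-ol | OC/C=C(C)/C=C/C=C(C)/C=C/C1=C(C)C[C@@H](O[Si](C)(C)C(C)(C)C)[C@H](O[Si](C)(C)C(C)(C)C)C1(C)C | intermediate
28 | [(2E,4E,6E,8E)-9-[(4R,5R)-4,5-bis[(tert-butyldimethylsilyl)oxy]-2,6,6-trimethylcyclohex-1-en-1-yl]-3,7-dimethylnona-2,4,6,8-tetraen-1-yl]triphenylphosphonium bromide | [Br-].c1ccccc1[P+](c1ccccc1)(c1ccccc1)C/C=C(C)/C=C/C=C(C)/C=C/C1=C(C)C[C@@H](O[Si](C)(C)C(C)(C)C)[C@H](O[Si](C)(C)C(C)(C)C)C1(C)C | intermediate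
29 | ethyl (2E,4E)-5-[(4R,5R)-5-[(tert-butyldimethylsilyl)oxy]-2,6,6-trimethyl-4-[(triethylsilyl)oxy]cyclohex-1-en-1-yl]-3-methylpenta-2,4-dienoate | CCOC(=O)/C=C(C)/C=C/C1=C(C)C[C@@H](O[Si](CC)(CC)CC)[C@H](O[Si](C)(C)C(C)(C)C)C1(C)C | intermediate
30 | (2E,4E)-5-[(4R,5R)-5-[(tert-butyldimethylsilyl)oxy]-2,6,6-trimethyl-4-[(triethylsilyl)oxy]cyclohex-1-en-1-yl]-3-methylpenta-2,4-dien-1-ol | OC/C=C(C)/C=C/C1=C(C)C[C@@H](O[Si](CC)(CC)CC)[C@H](O[Si](C)(C)C(C)(C)C)C1(C)C | intermediate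
31 | (2E,4E)-5-[(4R,5R)-5-[(tert-butyldimethylsilyl)oxy]-2,6,6-trimethyl-4-[(triethylsilyl)oxy]cyclohex-1-en-1-yl]-3-methylpenta-2,4-dienal | O=C/C=C(C)/C=C/C1=C(C)C[C@@H](O[Si](CC)(CC)CC)[C@H](O[Si](C)(C)C(C)(C)C)C1(C)C | intermediate
32 | ethyl (2E,4E,6E,8E)-9-[(4R,5R)-5-[(tert-butyldimethylsilyl)oxy]-2,6,6-trimethyl-4-[(triethylsilyl)oxy]cyclohex-1-en-1-yl]-3,7-dimethylnona-2,4,6,8-tetraenoate | CCOC(=O)/C=C(C)/C=C/C=C(C)/C=C/C1=C(C)C[C@@H](O[Si](CC)(CC)CC)[C@H](O[Si](C)(C)C(C)(C)C)C1(C)C | intermediate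
33 | (2E,4E,6E,8E)-9-[(4R,5R)-5-[(tert-butyldimethylsilyl)oxy]-2,6,6-trimethyl-4-[(triethylsilyl)oxy]cyclohex-1-en-1-yl]-3,7-dimethylnona-2,4,6,8-tetraen-1-ol | OC/C=C(C)/C=C/C=C(C)/C=C/C1=C(C)C[C@@H](O[Si](CC)(CC)CC)[C@H](O[Si](C)(C)C(C)(C)C)C1(C)C | intermediate
34 | (2E,4E,6E,8E)-9-[(4R,5R)-5-[(tert-butyldimethylsilyl)oxy]-2,6,6-trimethyl-4-[(triethylsilyl)oxy]cyclohex-1-en-1-yl]-3,7-dimethylnona-2,4,6,8-tetraenal | O=C/C=C(C)/C=C/C=C(C)/C=C/C1=C(C)C[C@@H](O[Si](CC)(CC)CC)[C@H](O[Si](C)(C)C(C)(C)C)C1(C)C | intermediate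
35 | phosphonium ylide of 28 (not isolated) | c1ccccc1[P+](c1ccccc1)(c1ccccc1)[CH-]/C=C(C)/C=C/C=C(C)/C=C/C1=C(C)C[C@@H](O[Si](C)(C)C(C)(C)C)[C@H](O[Si](C)(C)C(C)(C)C)C1(C)C | intermediate
36 | (15Z)-(2R,3R,2'R,3'R)-2,3,2'-tris(tert-butyldimethylsilyloxy)-3'-(triethylsilyloxy)-β,β-carotene (not isolated) | CC1=C(/C=C/C(C)=C/C=C/C(C)=C/C=C\C=C(C)\C=C\C=C(C)\C=C\C2=C(C)C[C@@H](O[Si](CC)(CC)CC)[C@H](O[Si](C)(C)C(C)(C)C)C2(C)C)C(C)(C)[C@@H](O[Si](C)(C)C(C)(C)C)[C@H](O[Si](C)(C)C(C)(C)C)C1 | intermediate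
37 | (all-E)-(2R,3R,2'R,3'R)-2,3,2'-tris(tert-butyldimethylsilyloxy)-3'-(triethylsilyloxy)-β,β-carotene | CC1=C(/C=C/C(C)=C/C=C/C(C)=C/C=C/C=C(C)/C=C/C=C(C)/C=C/C2=C(C)C[C@@H](O[Si](CC)(CC)CC)[C@H](O[Si](C)(C)C(C)(C)C)C2(C)C)C(C)(C)[C@@H](O[Si](C)(C)C(C)(C)C)[C@H](O[Si](C)(C)C(C)(C)C)C1 | intermediate
38 | (all-E)-(2R,3R,2'R,3'R)-2,3,2'-tris(tert-butyldimethylsilyloxy)-β,β-caroten-3'-ol | CC1=C(/C=C/C(C)=C/C=C/C(C)=C/C=C/C=C(C)/C=C/C=C(C)/C=C/C2=C(C)C[C@@H](O)[C@H](O[Si](C)(C)C(C)(C)C)C2(C)C)C(C)(C)[C@@H](O[Si](C)(C)C(C)(C)C)[C@H](O[Si](C)(C)C(C)(C)C)C1 | intermediate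
39 | pyridinium (all-E)-(2R,3R,2'R,3'R)-2,3,2'-tris(tert-butyldimethylsilyloxy)-β,β-caroten-3'-yl sulfate | CC1=C(/C=C/C(C)=C/C=C/C(C)=C/C=C/C=C(C)/C=C/C=C(C)/C=C/C2=C(C)C[C@@H](OS(=O)(=O)[O-])[C@H](O[Si](C)(C)C(C)(C)C)C2(C)C)C(C)(C)[C@@H](O[Si](C)(C)C(C)(C)C)[C@H](O[Si](C)(C)C(C)(C)C)C1.c1cc[nH+]cc1 | intermediate
40 | (all-E)-(2R,3R,2'R,3'R)-2,3,2'-trihydroxy-β,β-caroten-3'-yl hydrogen sulfate (CNP0229621.3) | CC1=C(/C=C/C(C)=C/C=C/C(C)=C/C=C/C=C(C)/C=C/C=C(C)/C=C/C2=C(C)C[C@@H](OS(=O)(=O)O)[C@H](O)C2(C)C)C(C)(C)[C@@H](O)[C@H](O)C1 | target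

**Step count and risks**

Total steps: 33. Longest linear sequence: 23 steps from (R)-pantolactone 4 (steps 2–11, 13–15, 24–29 and 30–33).

Steps most likely to fail:

1. Step 10 (key step). The C6 vinylcarbene may fail to engage the hindered isopropenyl group, so that the alkyne is drained into the open-chain butadiene or into oligomers, or closure may take the endo course. Fallback: set out from 12 and split the event into two known reactions. Cross enyne metathesis with ethylene at room temperature (the same catalyst, CH2Cl2, ethylene) should stop at the triene tert-butyl{[(4R,5R)-5-[(4-methoxybenzyl)oxy]-2,6,6-trimethyl-7-methylidenenona-1,8-dien-4-yl]oxy}dimethylsilane F1. Ring-closing diene metathesis of its two 1,1-disubstituted alkenes then follows, with a ruthenium catalyst built for tetrasubstituted olefins, [1,3-bis(2-methylphenyl)imidazolidin-2-ylidene]Cl2Ru=CH(C6H4-2-OiPr), in toluene at 80–100 °C under an argon sweep that carries off ethylene. This comes back to the route at 13.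

2. Step 18 and its twin on the other half, step 24. Slow insertion at the hindered diene terminus may let the iodoester be lost by dehydroiodination, and the allylpalladium intermediate may eliminate toward the ring or erode the E geometry. Fallback: set out from 15 and dihydroxylate the exposed vinyl group (K2OsO4·2H2O cat., N-methylmorpholine N-oxide, acetone/H2O; the tetrasubstituted ring alkene is too hindered to react) to 1-[(4R,5R)-4,5-bis(tert-butyldimethylsilyloxy)-2,6,6-trimethylcyclohex-1-en-1-yl]ethane-1,2-diol F2. Cleavage with NaIO4 gives (4R,5R)-4,5-bis(tert-butyldimethylsilyloxy)-2,6,6-trimethylcyclohex-1-ene-1-carbaldehyde F3, and a Horner–Wadsworth–Emmons reaction of F3 with the anion of phosphonate 25 brings in C8–C11 at once and returns to the route at 22. From 18 the same three operations lead through 1-[(4R,5R)-5-(tert-butyldimethylsilyloxy)-2,6,6-trimethyl-4-(triethylsilyloxy)cyclohex-1-en-1-yl]ethane-1,2-diol F4 and (4R,5R)-5-(tert-butyldimethylsilyloxy)-2,6,6-trimethyl-4-(triethylsilyloxy)cyclohex-1-ene-1-carbaldehyde F5 back to 29.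

3. Step 33. Removal of the neopentyl silyl ethers at O2 and O2' may stay incomplete under conditions mild enough for the anionic polyene sulfate, or the sulfate may be solvolysed during acidification. Fallback: set out from 38 and remove all three silyl groups first, where no sulfate is at risk (Bu4NF, THF, 40 °C), to give (all-E)-(2R,3R,2'R,3'R)-β,β-carotene-2,3,2',3'-tetrol F6. The twofold symmetry of F6 makes O3 and O3' the same site, and the neopentyl O2 and O2' should react far more slowly. Sulfation with about one equivalent of SO3·pyridine at 0 °C, followed by the same cold acidification, therefore comes back to the route at the target 40, with unreacted F6 recycled and the bis-sulfate removed by chromatography.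

Further compounds
F1 | step 10 | tert-butyl{[(4R,5R)-5-[(4-methoxybenzyl)oxy]-2,6,6-trimethyl-7-methylidenenona-1,8-dien-4-yl]oxy}dimethylsilane | C=CC(=C)C(C)(C)[C@@H](OCc1ccc(OC)cc1)[C@H](O[Si](C)(C)C(C)(C)C)CC(C)=C
F2 | step 18 | 1-[(4R,5R)-4,5-bis(tert-butyldimethylsilyloxy)-2,6,6-trimethylcyclohex-1-en-1-yl]ethane-1,2-diol (both C7 epimers) | OCC(O)C1=C(C)C[C@@H](O[Si](C)(C)C(C)(C)C)[C@H](O[Si](C)(C)C(C)(C)C)C1(C)C
F3 | step 18 | (4R,5R)-4,5-bis(tert-butyldimethylsilyloxy)-2,6,6-trimethylcyclohex-1-ene-1-carbaldehyde | O=CC1=C(C)C[C@@H](O[Si](C)(C)C(C)(C)C)[C@H](O[Si](C)(C)C(C)(C)C)C1(C)C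
F4 | step 24 | 1-[(4R,5R)-5-(tert-butyldimethylsilyloxy)-2,6,6-trimethyl-4-(triethylsilyloxy)cyclohex-1-en-1-yl]ethane-1,2-diol (both C7' epimers) | OCC(O)C1=C(C)C[C@@H](O[Si](CC)(CC)CC)[C@H](O[Si](C)(C)C(C)(C)C)C1(C)C
F5 | step 24 | (4R,5R)-5-(tert-butyldimethylsilyloxy)-2,6,6-trimethyl-4-(triethylsilyloxy)cyclohex-1-ene-1-carbaldehyde | O=CC1=C(C)C[C@@H](O[Si](CC)(CC)CC)[C@H](O[Si](C)(C)C(C)(C)C)C1(C)C
F6 | step 33 | (all-E)-(2R,3R,2'R,3'R)-β,β-carotene-2,3,2',3'-tetrol | CC1=C(/C=C/C(C)=C/C=C/C(C)=C/C=C/C=C(C)/C=C/C=C(C)/C=C/C2=C(C)C[C@@H](O)[C@H](O)C2(C)C)C(C)(C)[C@@H](O)[C@H](O)C1
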